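Slowness frames this comparison. After 3.00 min at 70 °C, the eta run had turned 26.7 % of its starting material into product, so a stop at 4.0 min is likely to catch a curve still climbing.

| flask | starting material | reagent | free catalyst | temperature | remark | time |
|---|---|---|---|---|---|---|
| zeta | 13 mM | 1 equiv | 10 mol% | 55 °C | run made earlier |  |
| eta | 37 mM | 1 equiv | 10 mol% | 70 °C | run made earlier |  |
| delta | 41 mM | 1 equiv | 15 mol% | 55 °C | run made earlier |  |
| alder | 15 mM | 1.00 equiv | 15 mol% | 70 °C |  | 4.0 min |
| ash | 41 mM | 1.00 equiv | 10 mol% | 70 °C |  | 4.0 min |

- zeta (time / min: product / %): 0.667: 0; 2.00: 2.5; 4.00: 4.5; 6.00: 10.4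
- eta (time / min: product / %): 0.250: 0; 0.500: 2.8; 1.33: 10.0; 3.00: 26.7
- delta (time / min: product / %): 0.500: 1.2; 1.00: 2.9; 3.00: 15.6; 6.00: 30.2

(scatter of a reading: 1 percentage point)

- the earlier runs were read with a standard deviation of 1 percentage point
- steps that have been proposed: catalyst intermediate A <-> catalyst intermediate B; starting material + free catalyst -> catalyst intermediate A; catalyst intermediate C -> catalyst intermediate D; catalyst intermediate D -> by-product + catalyst intermediate E; catalyst intermediate E -> free catalyst + product; reagent + catalyst intermediate B <-> catalyst intermediate C
- where the amount of starting material changes, what is given in equivalents or mol% on it follows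

* which one finishes higher in amount of product, in percent of the starting material charged ("neither" within 2 percentage points) (alder / ash / neither)
* amount of product at the end, in percent of the starting material charged, alder
* amount of product at the end, in percent of the starting material charged, ash

The question can be turned round: what would alder need in order to draw level with ash? Product, as a fraction of the charge, equals catalyst, as a fraction of the charge, times the turnover number, which counts how often each catalyst has gone round. Alder carries 15 mol% and ash 10 mol%, so alder draws level once its turnover number reaches 0.667 of ash's. This ratio, ash's loading over alder's, is the break-even turnover ratio.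

Alder is the more dilute flask. At 6.00 min and 55 °C, zeta at 13 mM shows 0.517 of the turnover number of delta at 41 mM, a reading uncertain by about 0.0497 from the scatter of zeta's reading, and these two runs differ in loading as well as in concentration. The concentration ratio of alder to ash is 0.366, against 0.317 for zeta to delta, but the temperature differs and the loadings lie the other way round. Taking that reading over to alder and ash, the reckoning made here, which is not the forecast's, puts alder's ratio below break-even, with about 0.775 of ash's product, so it names ash.

The forecast also names ash, with 37 % for ash and 27 % for alder, holding that “Turnover therefore rises with concentration, but less than proportionally”.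

    catalyst intermediate A ⇌ catalyst intermediate B (K = 0.450, k = 3.50 s⁻¹, Ea = 69.0 kJ mol⁻¹, ΔH = −27.0 kJ mol⁻¹)
    starting material + free catalyst → catalyst intermediate A (k = 7.50 M⁻¹ s⁻¹, Ea = 42.0 kJ mol⁻¹)
    catalyst intermediate C → catalyst intermediate D (k = 0.820 s⁻¹, Ea = 95.0 kJ mol⁻¹)
    catalyst intermediate D → by-product + catalyst intermediate E (k = 0.100 s⁻¹, Ea = 87.0 kJ mol⁻¹)
    catalyst intermediate E → free catalyst + product (k = 0.820 s⁻¹, Ea = 93.0 kJ mol⁻¹)
    reagent + catalyst intermediate B ⇌ catalyst intermediate C (K = 16.0 M⁻¹, k = 2.70 M⁻¹ s⁻¹, Ea = 51.0 kJ mol⁻¹, ΔH = 10.0 kJ mol⁻¹)
    (constants at 70 °C)

Ash gave 37.1 % and alder 24.6 %, so alder's turnover number was 0.441 of ash's, lower than the break-even 0.667. A flask with alder's loading and ash's 41 mM of starting material gave 50.6 %; its ratio to ash, 0.908, stands above break-even, and it passed ash. Neither alder nor ash was at rest at 4.0 min, with 62 % and 54 % of their starting material left. Ten times the time brings alder to 93.5 % and ash to 97.9 %, narrowing the gap from 12 percentage points to 4.4 points.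

(The numbers in the tables stem from a simulated flask with made-up constants, noise included.)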